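Readings and results were generated by integration on assumed constants, noise included.

A one-step world, with X going to L while D stands by, holds L to half of the charge, yet the grey run reads 98% at 2.08 d, well past that mark, so D is feeding X while Q consumes X, which is a dynamic kinetic resolution.

| flask | X | D | Q | Z | remark | time |
|---|---|---|---|---|---|---|
| grey | 0.34 M | 0.34 M | 1 M | 21 mM | run made earlier |  |
| blue | 0.17 M | 0.17 M | 0.68 M | 21 mM | run made earlier |  |
| summer | 0.34 M | 0.34 M | 0.680 M | 21 mM |  | 4.0 d |
| dusk | 0.34 M | 0.34 M | 0.680 M | 10 mM |  | 4.0 d |

| run | time / d | L / % | J / % |
|---|---|---|---|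
| grey | 0.333 | 64 | 2 |
| grey | 0.625 | 81 | 1 |
| grey | 1.04 | 88 | 3 |
| grey | 1.25 | 92 | 5 |
| grey | 1.67 | 93 | 4 |
| grey | 2.08 | 98 | 3 |
| grey | 2.50 | 96 | 6 |
| blue | 0.125 | 30 | 0 |
| blue | 0.333 | 56 | 3 |
| blue | 0.625 | 78 | 2 |
| blue | 1.04 | 87 | 3 |
| blue | 1.67 | 93 | 4 |
| blue | 2.08 | 95 | 2 |
| blue | 2.50 | 96 | 3 |

(scatter of a reading: 1.5 percentage points)

- which of the two ends with the higher excess of L over J in the product ("neither" if they lie within 2 percentage points) (summer / dusk / neither)
- excess of L over J in the product at the end, summer
- excess of L over J in the product at the end, dusk

- Q is single-handed; X and D are mirror images of each other, charged as a racemate, each of them at the stated concentration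
- the numbers in the tables scatter with a standard deviation of 1.5 percentage points
- an excess is the difference of the two amounts in percent of their sum
- an excess is below zero if the other one leads
- no earlier run changes the charge of Z; that part of a forecast is a guess
- the handed part of Q does not stay in what it makes, so the products of the two hands are mirror images too

What do you carry to the new flasks? The small thing rather than the large one: the last two readings of grey and blue together give 0.0364 for the leak, the amount of J per amount of L in the product, and since an excess is a difference over a sum, it equals one minus the leak over one plus the leak, here 93.0%.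

Why pool two runs with different charges? Their mean late J values lie 2 percentage points apart while each reading scatters by 1.5 points, so I don't try to part them, and summer takes its Q from blue and its X from grey.

How firm is that excess? The scatter on the pooled J carries through to about 1.6 points on it.

And the weak spot? Dusk charges 10 mM of Z against 21 mM, and no earlier run moved Z, so I commit to 93.0% for summer and carry the same figure to dusk only as a guess, which makes my call neither.

The forecast gives 93% for summer, 92% for dusk and neither, adding of dusk: “this is a guess, so the range is wider and skewed low”.

Summer ends at 94.5% and dusk at 93.5%, which makes the call neither, and summer's J of 2.56% on L of 91.1% at 4.00 d is a leak of 0.0281.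

Q + X → L (k = 1.30 × 10⁻⁴ /M/s); Q + D → J (k = 2.90 × 10⁻⁶ /M/s); X + G ⇌ D + G, rate k3*[G]*[X] forward; the back reaction follows from the equilibrium constant (k = 0.00370 /M/s); Z → G (k = 7.10 × 10⁻⁴ /s) At 0.265 d in summer, Q goes to L 32 times as fast as to J. The neighbour of summer charged with 2.7 M of Q ends with J of 5.93% on L of 94.1%, a leak of 0.0630, larger than summer's, and that leak is an excess of 88.1%.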